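**Retrosynthetic overview**

1. Ring C is closed last. O1–C2 comes from acid cyclodehydration of a 2‑alkoxy‑1,3‑diketone, C2–C3 from C‑aroylation of the C3 enolate of a ring‑A aryl ketone with the ring‑B acid chloride, and C4–C4a from directed ortho‑lithiation of the ring‑A phenol MOM ether.
2. The plan rests on ring A: a phloroglucinol whose C8 carries the quaternary 1,1‑dimethylallyl group between C8a–O1 and C7–O7, with C5–O5 para to it. It is built de novo from 3‑ethoxycyclobutenone and a TIPS ynol ether that already holds the quaternary carbon (bonds C8–C8a, C6–C7, then C4a–C8a). This gives O1 as free OH, O7 as OTIPS and O5 as OEt, and C4a as the only CH between OH and OEt.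
3. Ring B comes from 6‑bromoveratraldehyde: catechol, 4‑O‑(1,1‑dimethylpropargyl) ether, Claisen/oxa‑6π closure to the 2,2‑dimethylchromene, CHO to CO2H, then Br to prenyl via aryllithium/copper and prenyl bromide.
4. Order of ring formation: ring A (benzannulation); the pyran ring on ring B (separate branch); the pyranone ring C; then cleavage of the O5 ethyl and O7 silyl ethers.

Key step: step 4

Remark on the chemistry: the target has no stereocentre and no configurationally defined acyclic double bond (the 2H‑chromene alkene is ring‑constrained), so no stereochemical control is needed. LiTMP, LiHMDS and MgI2·OEt2 are taken as preformed reagents.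

**Route**

Step 1
Reactants: 1 2,2‑dimethylbut‑3‑enoic acid
Product: 2 ethyl 2,2‑dimethylbut‑3‑enoate
Conditions: EtI, K2CO3, DMF, rt
Reagents that add atoms: iodoethane CCI
Why: Carboxylate O‑alkylation (SN2) should give the ester needed for the ynolate homologation without touching the terminal alkene.

Step 2
Reactants: 2 ethyl 2,2‑dimethylbut‑3‑enoate
Product: 4 triisopropyl[(3,3‑dimethylpent‑4‑en‑1‑yn‑1‑yl)oxy]silane, via lithium ynolate 3 (not isolated)
Conditions: CH2Br2, LiTMP, THF, −78 °C; LiHMDS, −78 °C; n‑BuLi, −78 °C → rt; TIPSCl, 0 °C → rt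
Reagents that add atoms: dibromomethane BrCBr; triisopropylsilyl chloride CC(C)[Si](Cl)(C(C)C)C(C)C
Why: Kowalski ester‑to‑ynolate homologation, in which LiCHBr2 adds to the ester, the derived α,α‑dibromo ketone enolate undergoes Br/Li exchange and 1,2‑shift of the tertiary allylic group to ynolate 3, and the bulky silyl chloride traps it on oxygen as the stable TIPS ynol ether.

Step 3
Reactants: 5 ethoxyacetylene
Product: 7 3‑ethoxycyclobut‑2‑en‑1‑one, via ketene 6 (not isolated)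
Conditions: AcCl (slow addition), Et3N, MeCN, 0 °C → rt
Reagents that add atoms: acetyl chloride CC(Cl)=O
Why: Ketene formed in the flask by dehydrochlorination of acetyl chloride should undergo regiospecific [2+2] cycloaddition with the electron‑rich ynol ether, the terminal alkyne carbon bonding to the ketene carbonyl carbon.

Step 4
Reactants: 7 3‑ethoxycyclobut‑2‑en‑1‑one; 4 triisopropyl[(3,3‑dimethylpent‑4‑en‑1‑yn‑1‑yl)oxy]silane
Product: 12 5‑ethoxy‑2‑(2‑methylbut‑3‑en‑2‑yl)‑3‑[(triisopropylsilyl)oxy]phenol, via vinylketene 8 (not isolated), via vinylcyclobutenone 9 (not isolated), via dienylketene 10 (not isolated), via cyclohexadienone 11 (not isolated)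
Conditions: PhMe (degassed), 80 °C → 110 °C, sealed tube
Reagents that add atoms: none
Why: Heating opens 7 by 4π‑electrocyclic cleavage of the C1–C4 bond to ethoxy vinylketene 8, and the ynol ether 4 adds to the ketene C=C in a [2+2] cycloaddition in which its alkyl‑bearing carbon bonds to the ketene carbonyl carbon (C8–C8a) and its silyloxy carbon to the ketene α‑carbon (C6–C7), giving vinylcyclobutenone 9. A second 4π opening gives dienylketene 10, and ring A closes by thermal disrotatory 6π‑electrocyclisation between the ketene carbon and the terminal CH2 (C4a–C8a), after which cyclohexadienone 11 tautomerises to phenol 12. This is the Danheiser benzannulation of a cyclobutenone with a siloxyalkyne, applied here to a 3‑alkoxycyclobutenone. No stereocentre survives, because the sp3 carbon of 9 is lost on ring opening. The selectivity needed is the orientation of the [2+2] step, and it is fixed by the ynol‑ether polarisation of 4, whose carbon β to oxygen is the nucleophilic terminus; this places the quaternary group between the new OH and the OTIPS and puts the ethoxy group para to it. The quaternary carbon arrives on the alkyne, so no substitution at a hindered aromatic position is required, and the three oxygens emerge differentiated as OH (O1), OTIPS (O7) and OEt (O5).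

Step 5
Reactants: 12 5‑ethoxy‑2‑(2‑methylbut‑3‑en‑2‑yl)‑3‑[(triisopropylsilyl)oxy]phenol
Product: 13 triisopropyl[5‑ethoxy‑3‑(methoxymethoxy)‑2‑(2‑methylbut‑3‑en‑2‑yl)phenoxy]silane
Conditions: NaH, MOMCl, THF, 0 °C → rt
Reagents that add atoms: chloromethyl methyl ether COCCl
Why: O‑alkylation of the hindered sodium phenoxide installs the MOM acetal, which directs the next metalation and is lost later in the acidic ring‑closure step.

Step 6
Reactants: 14 methyl glycolate
Product: 15 methyl 2‑(methoxymethoxy)acetate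
Conditions: MOMCl, iPr2NEt, CH2Cl2, 0 °C → rt
Reagents that add atoms: chloromethyl methyl ether COCCl
Why: Standard MOM protection of a primary alcohol under amine base leaves the ester untouched.

Step 7
Reactants: 15 methyl 2‑(methoxymethoxy)acetate
Product: 16 N‑methoxy‑2‑(methoxymethoxy)‑N‑methylacetamide
Conditions: MeNHOMe·HCl, iPrMgCl, THF, −20 °C
Reagents that add atoms: N,O‑dimethylhydroxylamine hydrochloride CNOC.Cl
Why: Acyl substitution of the ester by the chloromagnesium amide of N,O‑dimethylhydroxylamine gives the Weinreb amide.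

Step 8
Reactants: 13 triisopropyl[5‑ethoxy‑3‑(methoxymethoxy)‑2‑(2‑methylbut‑3‑en‑2‑yl)phenoxy]silane; 16 N‑methoxy‑2‑(methoxymethoxy)‑N‑methylacetamide
Product: 18 1‑[6‑ethoxy‑2‑(methoxymethoxy)‑3‑(2‑methylbut‑3‑en‑2‑yl)‑4‑[(triisopropylsilyl)oxy]phenyl]‑2‑(methoxymethoxy)ethan‑1‑one, via aryllithium 17 (not isolated)
Conditions: n‑BuLi, THF, 0 °C; then 16, −78 °C → 0 °C; aq. NH4Cl
Reagents that add atoms: none
Why: Directed ortho‑metalation should lithiate only the CH flanked by the two coordinating ethers OMOM and OEt (C4a), since the other CH lies next to the bulky non‑coordinating OTIPS, and the aryllithium adds once to the Weinreb amide through its chelated tetrahedral intermediate.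

Step 9
Reactants: 19 6‑bromoveratraldehyde (2‑bromo‑4,5‑dimethoxybenzaldehyde)
Product: 20 2‑bromo‑4,5‑dihydroxybenzaldehyde
Conditions: BBr3, CH2Cl2, −78 °C → rt; H2O
Reagents that add atoms: none
Why: Lewis‑acid ether cleavage with BBr3 removes both aryl methyl groups while the aldehyde and aryl bromide are tolerated.

Step 10
Reactants: 20 2‑bromo‑4,5‑dihydroxybenzaldehyde; 21 3‑chloro‑3‑methylbut‑1‑yne
Product: 22 2‑bromo‑5‑hydroxy‑4‑[(2‑methylbut‑3‑yn‑2‑yl)oxy]benzaldehyde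
Conditions: DBU (1 equiv), CuCl2·2H2O (cat.), MeCN, 0 °C
Reagents that add atoms: none
Why: The hydroxyl para to the formyl group is the more acidic, so one equivalent of base forms that phenoxide, which is alkylated by the copper‑activated tertiary propargylic chloride (copper‑catalysed propargylic etherification).

Step 11
Reactants: 22 2‑bromo‑5‑hydroxy‑4‑[(2‑methylbut‑3‑yn‑2‑yl)oxy]benzaldehyde
Product: 23 2‑bromo‑5‑(methoxymethoxy)‑4‑[(2‑methylbut‑3‑yn‑2‑yl)oxy]benzaldehyde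
Conditions: MOMCl, iPr2NEt, CH2Cl2, 0 °C → rt
Reagents that add atoms: chloromethyl methyl ether COCCl
Why: MOM protection of the remaining phenol blocks that oxygen through the thermal and organometallic steps and is removed in the final acid step.

Step 12
Reactants: 23 2‑bromo‑5‑(methoxymethoxy)‑4‑[(2‑methylbut‑3‑yn‑2‑yl)oxy]benzaldehyde
Product: 24 5‑bromo‑8‑(methoxymethoxy)‑2,2‑dimethyl‑2H‑chromene‑6‑carbaldehyde
Conditions: PhNEt2, 170 °C
Reagents that add atoms: none
Why: Aryl propargyl ether Claisen rearrangement to the only free ortho carbon, followed by 1,5‑hydrogen shift and oxa‑6π electrocyclisation, should give the 2,2‑dimethyl‑2H‑chromene, the other ortho position being blocked by OMOM.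

Step 13
Reactants: 24 5‑bromo‑8‑(methoxymethoxy)‑2,2‑dimethyl‑2H‑chromene‑6‑carbaldehyde
Product: 25 5‑bromo‑8‑(methoxymethoxy)‑2,2‑dimethyl‑2H‑chromene‑6‑carboxylic acid
Conditions: NaClO2, NaH2PO4, 2‑methyl‑2‑butene, t‑BuOH/H2O, rt
Reagents that add atoms: sodium chlorite [Na+].[O-]Cl=O
Why: Pinnick oxidation converts the aldehyde into the acid under buffered conditions, the hypochlorite by‑product being scavenged so that the chromene alkene and the MOM acetal are spared.

Step 14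
Reactants: 25 5‑bromo‑8‑(methoxymethoxy)‑2,2‑dimethyl‑2H‑chromene‑6‑carboxylic acid; 26 prenyl bromide (1‑bromo‑3‑methylbut‑2‑ene)
Product: 28 8‑(methoxymethoxy)‑2,2‑dimethyl‑5‑(3‑methylbut‑2‑en‑1‑yl)‑2H‑chromene‑6‑carboxylic acid, via dilithio carboxylate 27 (not isolated)
Conditions: n‑BuLi (2.1 equiv), THF, −78 °C; CuBr·SMe2 (cat.), then 26, −78 °C → 0 °C; dilute HCl
Reagents that add atoms: none
Why: Deprotonation of the acid and fast Br/Li exchange at −78 °C give the ortho‑lithiated lithium benzoate, whose copper‑mediated SN2 allylation with prenyl bromide should deliver the linear prenyl group, since attack through the tertiary terminus would build a quaternary carbon between two ortho substituents.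

Step 15
Reactants: 18 1‑[6‑ethoxy‑2‑(methoxymethoxy)‑3‑(2‑methylbut‑3‑en‑2‑yl)‑4‑[(triisopropylsilyl)oxy]phenyl]‑2‑(methoxymethoxy)ethan‑1‑one; 28 8‑(methoxymethoxy)‑2,2‑dimethyl‑5‑(3‑methylbut‑2‑en‑1‑yl)‑2H‑chromene‑6‑carboxylic acid
Product: 31 1‑[6‑ethoxy‑2‑(methoxymethoxy)‑3‑(2‑methylbut‑3‑en‑2‑yl)‑4‑[(triisopropylsilyl)oxy]phenyl]‑2‑(methoxymethoxy)‑3‑[8‑(methoxymethoxy)‑2,2‑dimethyl‑5‑(3‑methylbut‑2‑en‑1‑yl)‑2H‑chromen‑6‑yl]propane‑1,3‑dione (racemic at C2), via acid chloride 29 (not isolated), via lithium enolate 30 (not isolated)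
Conditions: 28, 1‑chloro‑N,N,2‑trimethylprop‑1‑en‑1‑amine, CH2Cl2, 0 °C → rt, evaporate; 18, LiHMDS (2.2 equiv), THF, −78 °C, then 29, −78 °C → 0 °C; aq. NH4Cl
Reagents that add atoms: none
Why: Claisen‑type C‑acylation of the chelated lithium enolate of the α‑alkoxy ketone by the aroyl chloride, made under neutral conditions with Ghosez's reagent so that the prenyl, chromene and MOM groups see no HCl, should give the 2‑alkoxy‑1,3‑diketone, with the excess base absorbing the more acidic product.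

Step 16
Reactants: 31 the 2‑(methoxymethoxy)‑1,3‑diketone from step 15
Product: 34 5‑ethoxy‑3‑hydroxy‑2‑[8‑hydroxy‑2,2‑dimethyl‑5‑(3‑methylbut‑2‑en‑1‑yl)‑2H‑chromen‑6‑yl]‑8‑(2‑methylbut‑3‑en‑2‑yl)‑7‑[(triisopropylsilyl)oxy]‑4H‑chromen‑4‑one, via phenol diketone 32 (not isolated), via bis‑MOM flavone 33 (not isolated)
Conditions: 3 M aq. HCl, MeOH/THF, 50 °C
Reagents that add atoms: none
Why: Acid first removes the aryl MOM group ortho to the carbonyl, the freed O1–H adds to the aroyl carbonyl and the hemiketal dehydrates (flavone cyclodehydration of a 1,3‑diketone), and the enol and aryl MOM acetals are then solvolysed while the hindered aryl TIPS ether, the chromene and the two prenyl‑type alkenes should persist.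

Step 17
Reactants: 34 5‑ethoxy‑3‑hydroxy‑2‑[8‑hydroxy‑2,2‑dimethyl‑5‑(3‑methylbut‑2‑en‑1‑yl)‑2H‑chromen‑6‑yl]‑8‑(2‑methylbut‑3‑en‑2‑yl)‑7‑[(triisopropylsilyl)oxy]‑4H‑chromen‑4‑one
Product: 35 3,5‑dihydroxy‑2‑[8‑hydroxy‑2,2‑dimethyl‑5‑(3‑methylbut‑2‑en‑1‑yl)‑2H‑chromen‑6‑yl]‑8‑(2‑methylbut‑3‑en‑2‑yl)‑7‑[(triisopropylsilyl)oxy]‑4H‑chromen‑4‑one
Conditions: MgI2·OEt2 (excess), THF, 60 °C; dilute HCl
Reagents that add atoms: none
Why: Chelation‑assisted dealkylation, in which magnesium bound between the C4 carbonyl and O5 activates only the peri ethyl ether for SN2 attack by iodide, should free the 5‑OH, while the silyl ether keeps O7 from adding to the neighbouring 1,1‑dimethylallyl group.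

Step 18
Reactants: 35 3,5‑dihydroxy‑2‑[8‑hydroxy‑2,2‑dimethyl‑5‑(3‑methylbut‑2‑en‑1‑yl)‑2H‑chromen‑6‑yl]‑8‑(2‑methylbut‑3‑en‑2‑yl)‑7‑[(triisopropylsilyl)oxy]‑4H‑chromen‑4‑one
Product: 36 broussoflavonol D, 3,5,7‑trihydroxy‑2‑[8‑hydroxy‑2,2‑dimethyl‑5‑(3‑methylbut‑2‑en‑1‑yl)‑2H‑chromen‑6‑yl]‑8‑(2‑methylbut‑3‑en‑2‑yl)‑4H‑chromen‑4‑one
Conditions: TBAF, AcOH, THF, 0 °C
Reagents that add atoms: none
Why: Fluoride cleaves the aryl silyl ether, and acetic acid buffering avoids exposing the polyphenolate to strongly basic conditions.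

**Compound list**

1 | 2,2‑dimethylbut‑3‑enoic acid | C=CC(C)(C)C(=O)O | starting material
2 | ethyl 2,2‑dimethylbut‑3‑enoate | C=CC(C)(C)C(=O)OCC | intermediate
3 | lithium 3,3‑dimethylpent‑4‑en‑1‑yn‑1‑olate (ynolate) | C=CC(C)(C)C#C[O-].[Li+] | intermediate (not isolated)
4 | triisopropyl[(3,3‑dimethylpent‑4‑en‑1‑yn‑1‑yl)oxy]silane | C=CC(C)(C)C#CO[Si](C(C)C)(C(C)C)C(C)C | intermediate
5 | ethoxyacetylene | CCOC#C | starting material
6 | ketene | C=C=O | intermediate (not isolated)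
7 | 3‑ethoxycyclobut‑2‑en‑1‑one | CCOC1=CC(=O)C1 | intermediate
8 | 3‑ethoxybuta‑1,3‑dien‑1‑one (vinylketene) | C=C(OCC)C=C=O | intermediate (not isolated)
9 | 4‑(1‑ethoxyvinyl)‑2‑(2‑methylbut‑3‑en‑2‑yl)‑3‑[(triisopropylsilyl)oxy]cyclobut‑2‑en‑1‑one (racemic) | O=C1C(C(C)(C)C=C)=C(O[Si](C(C)C)(C(C)C)C(C)C)C1C(OCC)=C | intermediate (not isolated)
10 | (3E)‑5‑ethoxy‑2‑(2‑methylbut‑3‑en‑2‑yl)‑3‑[(triisopropylsilyl)oxy]hexa‑1,3,5‑trien‑1‑one (dienylketene) | O=C=C(C(C)(C)C=C)/C(O[Si](C(C)C)(C(C)C)C(C)C)=C\C(OCC)=C | intermediate (not isolated)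
11 | 5‑ethoxy‑2‑(2‑methylbut‑3‑en‑2‑yl)‑3‑[(triisopropylsilyl)oxy]cyclohexa‑2,4‑dien‑1‑one | O=C1CC(OCC)=CC(O[Si](C(C)C)(C(C)C)C(C)C)=C1C(C)(C)C=C | intermediate (not isolated)
12 | 5‑ethoxy‑2‑(2‑methylbut‑3‑en‑2‑yl)‑3‑[(triisopropylsilyl)oxy]phenol | C=CC(C)(C)c1c(O)cc(OCC)cc1O[Si](C(C)C)(C(C)C)C(C)C | intermediate
13 | triisopropyl[5‑ethoxy‑3‑(methoxymethoxy)‑2‑(2‑methylbut‑3‑en‑2‑yl)phenoxy]silane | C=CC(C)(C)c1c(OCOC)cc(OCC)cc1O[Si](C(C)C)(C(C)C)C(C)C | intermediate
14 | methyl glycolate | COC(=O)CO | starting material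
15 | methyl 2‑(methoxymethoxy)acetate | COCOCC(=O)OC | intermediate
16 | N‑methoxy‑2‑(methoxymethoxy)‑N‑methylacetamide | COCOCC(=O)N(C)OC | intermediate
17 | [2‑ethoxy‑6‑(methoxymethoxy)‑5‑(2‑methylbut‑3‑en‑2‑yl)‑4‑(triisopropylsilyloxy)phenyl]lithium | C=CC(C)(C)c1c(OCOC)c([Li])c(OCC)cc1O[Si](C(C)C)(C(C)C)C(C)C | intermediate (not isolated)
18 | 1‑[6‑ethoxy‑2‑(methoxymethoxy)‑3‑(2‑methylbut‑3‑en‑2‑yl)‑4‑[(triisopropylsilyl)oxy]phenyl]‑2‑(methoxymethoxy)ethan‑1‑one | C=CC(C)(C)c1c(OCOC)c(C(=O)COCOC)c(OCC)cc1O[Si](C(C)C)(C(C)C)C(C)C | intermediate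
19 | 6‑bromoveratraldehyde | COc1cc(Br)c(C=O)cc1OC | starting material
20 | 2‑bromo‑4,5‑dihydroxybenzaldehyde | O=Cc1cc(O)c(O)cc1Br | intermediate
21 | 3‑chloro‑3‑methylbut‑1‑yne | C#CC(C)(C)Cl | starting material
22 | 2‑bromo‑5‑hydroxy‑4‑[(2‑methylbut‑3‑yn‑2‑yl)oxy]benzaldehyde | O=Cc1cc(O)c(OC(C)(C)C#C)cc1Br | intermediate
23 | 2‑bromo‑5‑(methoxymethoxy)‑4‑[(2‑methylbut‑3‑yn‑2‑yl)oxy]benzaldehyde | O=Cc1cc(OCOC)c(OC(C)(C)C#C)cc1Br | intermediate
24 | 5‑bromo‑8‑(methoxymethoxy)‑2,2‑dimethyl‑2H‑chromene‑6‑carbaldehyde | O=Cc1cc(OCOC)c2OC(C)(C)C=Cc2c1Br | intermediate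
25 | 5‑bromo‑8‑(methoxymethoxy)‑2,2‑dimethyl‑2H‑chromene‑6‑carboxylic acid | OC(=O)c1cc(OCOC)c2OC(C)(C)C=Cc2c1Br | intermediate
26 | prenyl bromide | CC(C)=CCBr | starting material
27 | lithium 5‑lithio‑8‑(methoxymethoxy)‑2,2‑dimethyl‑2H‑chromene‑6‑carboxylate | [Li]OC(=O)c1cc(OCOC)c2OC(C)(C)C=Cc2c1[Li] | intermediate (not isolated)
28 | 8‑(methoxymethoxy)‑2,2‑dimethyl‑5‑(3‑methylbut‑2‑en‑1‑yl)‑2H‑chromene‑6‑carboxylic acid | OC(=O)c1cc(OCOC)c2OC(C)(C)C=Cc2c1CC=C(C)C | intermediate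
29 | 8‑(methoxymethoxy)‑2,2‑dimethyl‑5‑(3‑methylbut‑2‑en‑1‑yl)‑2H‑chromene‑6‑carbonyl chloride | ClC(=O)c1cc(OCOC)c2OC(C)(C)C=Cc2c1CC=C(C)C | intermediate (not isolated)
30 | lithium (Z)‑enolate of 18 | C=CC(C)(C)c1c(OCOC)c(/C(O[Li])=C/OCOC)c(OCC)cc1O[Si](C(C)C)(C(C)C)C(C)C | intermediate (not isolated)
31 | 1‑[6‑ethoxy‑2‑(methoxymethoxy)‑3‑(2‑methylbut‑3‑en‑2‑yl)‑4‑[(triisopropylsilyl)oxy]phenyl]‑2‑(methoxymethoxy)‑3‑[8‑(methoxymethoxy)‑2,2‑dimethyl‑5‑(3‑methylbut‑2‑en‑1‑yl)‑2H‑chromen‑6‑yl]propane‑1,3‑dione (racemic) | C=CC(C)(C)c1c(OCOC)c(C(=O)C(OCOC)C(=O)c2cc(OCOC)c3OC(C)(C)C=Cc3c2CC=C(C)C)c(OCC)cc1O[Si](C(C)C)(C(C)C)C(C)C | intermediate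
32 | 1‑[6‑ethoxy‑2‑hydroxy‑3‑(2‑methylbut‑3‑en‑2‑yl)‑4‑[(triisopropylsilyl)oxy]phenyl]‑2‑(methoxymethoxy)‑3‑[8‑(methoxymethoxy)‑2,2‑dimethyl‑5‑(3‑methylbut‑2‑en‑1‑yl)‑2H‑chromen‑6‑yl]propane‑1,3‑dione (racemic) | C=CC(C)(C)c1c(O)c(C(=O)C(OCOC)C(=O)c2cc(OCOC)c3OC(C)(C)C=Cc3c2CC=C(C)C)c(OCC)cc1O[Si](C(C)C)(C(C)C)C(C)C | intermediate (not isolated)
33 | 5‑ethoxy‑3‑(methoxymethoxy)‑2‑[8‑(methoxymethoxy)‑2,2‑dimethyl‑5‑(3‑methylbut‑2‑en‑1‑yl)‑2H‑chromen‑6‑yl]‑8‑(2‑methylbut‑3‑en‑2‑yl)‑7‑[(triisopropylsilyl)oxy]‑4H‑chromen‑4‑one | C=CC(C)(C)c1c(O[Si](C(C)C)(C(C)C)C(C)C)cc(OCC)c2c(=O)c(OCOC)c(-c3cc(OCOC)c4c(c3CC=C(C)C)C=CC(C)(C)O4)oc12 | intermediate (not isolated)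
34 | 5‑ethoxy‑3‑hydroxy‑2‑[8‑hydroxy‑2,2‑dimethyl‑5‑(3‑methylbut‑2‑en‑1‑yl)‑2H‑chromen‑6‑yl]‑8‑(2‑methylbut‑3‑en‑2‑yl)‑7‑[(triisopropylsilyl)oxy]‑4H‑chromen‑4‑one | C=CC(C)(C)c1c(O[Si](C(C)C)(C(C)C)C(C)C)cc(OCC)c2c(=O)c(O)c(-c3cc(O)c4c(c3CC=C(C)C)C=CC(C)(C)O4)oc12 | intermediate
35 | 3,5‑dihydroxy‑2‑[8‑hydroxy‑2,2‑dimethyl‑5‑(3‑methylbut‑2‑en‑1‑yl)‑2H‑chromen‑6‑yl]‑8‑(2‑methylbut‑3‑en‑2‑yl)‑7‑[(triisopropylsilyl)oxy]‑4H‑chromen‑4‑one | C=CC(C)(C)c1c(O[Si](C(C)C)(C(C)C)C(C)C)cc(O)c2c(=O)c(O)c(-c3cc(O)c4c(c3CC=C(C)C)C=CC(C)(C)O4)oc12 | intermediate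
36 | broussoflavonol D | C=CC(C)(C)c1c(O)cc(O)c2c(=O)c(O)c(-c3cc(O)c4c(c3CC=C(C)C)C=CC(C)(C)O4)oc12 | target

**Step count and risks**

Total step count: 18. Longest linear sequence: 10 steps (19 → 36, steps 9–18); the ring‑A line from 1 is 9 steps.

Steps most likely to fail:

Step 4 (benzannulation). The donor‑stabilised cyclobutenone may open only at temperatures where the ynol ether isomerises by silyl shift or the vinylketene dimerises, so that the [2+2] capture is lost. The fallback sets out from ynol ether 4 and returns at phenol 12, generating the same vinylketene 8 at room temperature by 1,4‑dehydrochlorination instead of ring opening. Purchased ethyl (E)‑3‑ethoxybut‑2‑enoate would be saponified with LiOH to (E)‑3‑ethoxybut‑2‑enoic acid F1 and converted with oxalyl chloride into (E)‑3‑ethoxybut‑2‑enoyl chloride F2. Slow addition of F2 to 4 and Et3N in CH2Cl2 should trap the ketene as vinylcyclobutenone 9, which is then heated in toluene to give 12 by the same ring opening and 6π closure.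

Step 17 (O5 de‑ethylation). SN2 attack at the ethyl carbon may be too slow, and at the temperature then needed the Lewis acid may induce addition of a neighbouring oxygen to the prenyl or 1,1‑dimethylallyl alkene. The fallback sets out from 34 and arrives directly at target 36, changing from Lewis‑acid activation to an anionic dealkylation. Sodium ethanethiolate in DMF at 100–120 °C under argon should cleave the ethyl ether, whose phenoxide leaving group is stabilised by the C4 carbonyl, by SN2 at carbon under basic conditions that leave the alkenes untouched. The thiolate should also remove the aryl silyl group, so acidic work‑up gives 36 in one operation and no new compound is made.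

Step 15 (C‑aroylation). The enolate may be acylated on oxygen or twice, or the two hindered partners may react too slowly. The fallback sets out from ketone 18 and returns at phenol diketone 32, replacing the intermolecular acylation by an intramolecular aroyl transfer. The aryl MOM group ortho to the carbonyl would be removed selectively (NaHSO4·SiO2, CH2Cl2, rt) to give 1‑[6‑ethoxy‑2‑hydroxy‑3‑(2‑methylbut‑3‑en‑2‑yl)‑4‑[(triisopropylsilyl)oxy]phenyl]‑2‑(methoxymethoxy)ethan‑1‑one F3. Esterification of F3 with acid 28 (EDC, DMAP, CH2Cl2) would give the aryl ester 2‑[2‑(methoxymethoxy)acetyl]‑3‑ethoxy‑6‑(2‑methylbut‑3‑en‑2‑yl)‑5‑[(triisopropylsilyl)oxy]phenyl 8‑(methoxymethoxy)‑2,2‑dimethyl‑5‑(3‑methylbut‑2‑en‑1‑yl)‑2H‑chromene‑6‑carboxylate F4. Treatment of F4 with KOt‑Bu in THF at 0 °C should effect the Baker–Venkataraman O→C aroyl shift through a six‑membered transition state to 32, which is carried on under the conditions of step 16.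

Further compounds
F1 | step 4 | (E)‑3‑ethoxybut‑2‑enoic acid | CCO/C(C)=C/C(=O)O
F2 | step 4 | (E)‑3‑ethoxybut‑2‑enoyl chloride | CCO/C(C)=C/C(=O)Cl
F0 | step 17 | none | none
F3 | step 15 | 1‑[6‑ethoxy‑2‑hydroxy‑3‑(2‑methylbut‑3‑en‑2‑yl)‑4‑[(triisopropylsilyl)oxy]phenyl]‑2‑(methoxymethoxy)ethan‑1‑one | C=CC(C)(C)c1c(O)c(C(=O)COCOC)c(OCC)cc1O[Si](C(C)C)(C(C)C)C(C)C
F4 | step 15 | 2‑[2‑(methoxymethoxy)acetyl]‑3‑ethoxy‑6‑(2‑methylbut‑3‑en‑2‑yl)‑5‑[(triisopropylsilyl)oxy]phenyl 8‑(methoxymethoxy)‑2,2‑dimethyl‑5‑(3‑methylbut‑2‑en‑1‑yl)‑2H‑chromene‑6‑carboxylate | C=CC(C)(C)c1c(OC(=O)c2cc(OCOC)c3OC(C)(C)C=Cc3c2CC=C(C)C)c(C(=O)COCOC)c(OCC)cc1O[Si](C(C)C)(C(C)C)C(C)C
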